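Rings A and B are disconnected together: a 3-bromo-4-methoxy-2-pyrone joined through C4–C3–C2–C1 to a terminal alkyne gives, in one thermal Diels–Alder/retro-Diels–Alder operation, the C4a–C8a and C7–C8 bonds, ring B and the aromatic ring A with loss of CO2. The step exploits the ring A pattern: OMe at C6 (from pyrone C4), oxygen at C7 (placed as the pyrone C3 bromine, later borylated and oxidised) and unsubstituted C5 and C8 (pyrone C5–H, alkyne CH). The precursor is an open-chain diacetate with C1, C2 and C3 preset by catalytic alkynylation, auxiliary-controlled alkylation and trans-selective lactone alkylation with a ready-made bromopyrone.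

Key step: step 14

Remarks on the chemistry
- Abbreviations: Ar = 4-(benzyloxy)-3,5-dimethoxyphenyl; PyrCH2 = (3-bromo-4-methoxy-2-oxo-2H-pyran-6-yl)methyl. Locants C1–C8a are those of the tetralin target.
- Structure check: the cycloaddition precursor and its product are stereochemically consistent with the target (1S,2R,3R). The CIP label at C1 reads S in the silylalkynes, R in the free alkyne and S again in the tetralins; only priorities change, not geometry.
- Assumption: in step 3 the antipode of the bisphosphine that delivers the (S)-configured centre is used; the sense of induction is to be confirmed on the first run.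
- Design choices: the pyrone is brominated before it is attached, so no electrophilic bromination is run in the presence of the electron-rich aryl ring or the alkyne. The alkyne is unmasked last under neutral conditions, because the C1–H is benzylic and propargylic.

Step 1
Reactants: 1 syringaldehyde
Product: 2 4-(benzyloxy)-3,5-dimethoxybenzaldehyde
Conditions: BnBr, K2CO3, DMF, 60 °C
Reagents that add atoms: benzyl bromide, BrCc1ccccc1
Why: Williamson ether synthesis on the only acidic OH; the aldehyde is inert to carbonate.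

Step 2
Reactants: 2 4-(benzyloxy)-3,5-dimethoxybenzaldehyde; 3 Meldrum's acid (2,2-dimethyl-1,3-dioxane-4,6-dione)
Product: 4 5-[4-(benzyloxy)-3,5-dimethoxybenzylidene]-2,2-dimethyl-1,3-dioxane-4,6-dione
Conditions: pyrrolidine (cat.), AcOH (cat.), PhMe, rt
Reagents that add atoms: none
Why: Knoevenagel condensation of an aromatic aldehyde with a highly acidic cyclic malonate, which should go to completion with loss of water.

Step 3
Reactants: 4 the benzylidene Meldrum's acid; 5 ethynyltrimethylsilane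
Product: 6 5-[(1S)-1-Ar-3-(trimethylsilyl)prop-2-yn-1-yl]-2,2-dimethyl-1,3-dioxane-4,6-dione
Conditions: [Rh(OAc)(C2H4)2]2 (2.5 mol %), 3,5-Xyl-MeO-BIPHEP (5.5 mol %), 5 (excess), 1,4-dioxane/H2O, 15 °C → rt
Reagents that add atoms: none
Why: Rhodium-catalysed asymmetric conjugate alkynylation of an arylidene Meldrum's acid: an alkynyl complex of monovalent rhodium adds 1,4 and the chiral bisphosphine selects the alkylidene face, which sets C1.

Step 4
Reactants: 6 the alkynylated Meldrum's acid
Product: 8 (3S)-3-Ar-5-(trimethylsilyl)pent-4-ynoic acid, via malonic acid 7 (not isolated)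
Conditions: DMF/H2O (10:1), 100 °C
Reagents that add atoms: water, O
Why: Hydrolytic opening of the Meldrum's acid ring followed by thermal decarboxylation of the malonic acid; the neutral medium should leave the C–Si bond and C1 untouched.

Step 5
Reactants: 8 (3S)-3-Ar-5-(trimethylsilyl)pent-4-ynoic acid; 9 (4S)-4-benzyl-1,3-oxazolidin-2-one
Product: 11 (4S)-4-benzyl-3-[(3S)-3-Ar-5-(trimethylsilyl)pent-4-ynoyl]-1,3-oxazolidin-2-one, via mixed pivalic anhydride 10 (not isolated)
Conditions: PivCl, Et3N, THF, −20 °C; then 9, LiCl, −20 °C → rt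
Reagents that add atoms: pivaloyl chloride, CC(C)(C)C(Cl)=O (to intermediate 10 only; none stays in 11)
Why: N-acylation of the oxazolidinone through a mixed anhydride, with LiCl making Et3N a sufficient base; no stereocentre is involved.

Step 6
Reactants: 11 the N-acyl oxazolidinone; 12 tert-butyl bromoacetate
Product: 14 tert-butyl (3S,4S)-4-Ar-3-{[(4S)-4-benzyl-2-oxo-1,3-oxazolidin-3-yl]carbonyl}-6-(trimethylsilyl)hex-5-ynoate, via sodium enolate 13 (not isolated)
Conditions: NaN(SiMe3)2, THF, −78 °C; then 12, −78 → −40 °C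
Reagents that add atoms: sodium bis(trimethylsilyl)amide, C[Si](C)(C)[N-][Si](C)(C)C.[Na+] (sodium, to intermediate 13 only)
Why: Evans alkylation: the chelated Z enolate is alkylated on the face away from the C4 benzyl group of the auxiliary, which sets C2 independently of the neighbouring C1 centre.

Step 7
Reactants: 14 the alkylated imide
Product: 16 (4S)-4-[(1S)-1-Ar-3-(trimethylsilyl)prop-2-yn-1-yl]oxolan-2-one, via hydroxy ester 15 (not isolated)
Conditions: LiBH4, H2O (1 equiv), Et2O, 0 °C; then TFA, CH2Cl2, 0 °C → rt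
Reagents that add atoms: none
Why: Reductive cleavage of the imide by LiBH4 spares the tert-butyl ester, and acid then removes the tert-butyl group and closes the γ-lactone (lactonisation) without touching C1 or C2.

Step 8
Reactants: 17 4-methoxy-6-methyl-2H-pyran-2-one
Product: 18 3-bromo-4-methoxy-6-methyl-2H-pyran-2-one
Conditions: NBS, MeCN, rt, dark
Reagents that add atoms: N-bromosuccinimide, O=C1CCC(=O)N1Br
Why: Electrophilic bromination at C3, the most nucleophilic ring carbon (α to the carbonyl and β to the methoxy enol ether).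

Step 9
Reactants: 18 3-bromo-4-methoxy-6-methyl-2H-pyran-2-one
Product: 19 3-bromo-6-(bromomethyl)-4-methoxy-2H-pyran-2-one
Conditions: NBS, AIBN (cat.), PhCF3, reflux
Reagents that add atoms: N-bromosuccinimide, O=C1CCC(=O)N1Br
Why: Wohl–Ziegler radical bromination of the 6-methyl group, which is allylic to the pyrone diene; C3 is already blocked.

Step 10
Reactants: 16 the β-substituted lactone; 19 3-bromo-6-(bromomethyl)-4-methoxy-2H-pyran-2-one
Product: 21 (3R,4R)-3-(PyrCH2)-4-[(1S)-1-Ar-3-(trimethylsilyl)prop-2-yn-1-yl]oxolan-2-one, via lithium enolate 20 (not isolated)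
Conditions: LiN(SiMe3)2, THF, −78 °C; then 19, −78 → −50 °C
Reagents that add atoms: lithium bis(trimethylsilyl)amide, C[Si](C)(C)[N-][Si](C)(C)C.[Li+] (lithium, to intermediate 20 only)
Why: Alkylation of a β-substituted γ-butyrolactone enolate occurs anti to the bulky β-substituent, which sets C3 trans to C2; the primary allylic-type bromide reacts by SN2 while the vinylic bromide is inert.

Step 11
Reactants: 21 the trans lactone
Product: 22 (2R,3R)-2-[(1S)-1-Ar-3-(trimethylsilyl)prop-2-yn-1-yl]-3-(PyrCH2)butane-1,4-diol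
Conditions: LiBH4, THF, 0 °C → rt
Reagents that add atoms: none
Why: Borohydride reduction of a lactone to a 1,4-diol: the saturated γ-lactone is a much better hydride acceptor than the 4-methoxy-2-pyrone, whose carbonyl is deactivated as a doubly vinylogous carbonate, so the reduction should stop at the diol.

Step 12
Reactants: 22 the diol
Product: 23 (2R,3R)-2-[(1S)-1-Ar-3-(trimethylsilyl)prop-2-yn-1-yl]-3-(PyrCH2)butane-1,4-diyl diacetate
Conditions: Ac2O, pyridine, DMAP (cat.), CH2Cl2, 0 °C → rt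
Reagents that add atoms: acetic anhydride, CC(=O)OC(C)=O
Why: DMAP-catalysed acylation of the two primary alcohols, the only nucleophilic groups present.

Step 13
Reactants: 23 the silylalkyne diacetate
Product: 24 (2R,3R)-2-[(1R)-1-Ar-prop-2-yn-1-yl]-3-(PyrCH2)butane-1,4-diyl diacetate
Conditions: AgNO3 (0.2 equiv), acetone/H2O/CH2Cl2, rt
Reagents that add atoms: none
Why: Silver-catalysed protodesilylation of a trimethylsilylalkyne (monovalent silver forms a silver acetylide that water protonates) is neutral, so the acetates, the pyrone and the base-sensitive C1–H should survive.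

Step 14
Reactants: 24 the pyrone–alkyne diacetate
Product: 26 [(1S,2R,3R)-1-Ar-7-bromo-6-methoxy-1,2,3,4-tetrahydronaphthalene-2,3-diyl]bis(methylene) diacetate, via bridged lactone adduct 25 (not isolated)
Conditions: 1,2-dichlorobenzene (0.01 M, degassed), BHT (cat.), 180 °C, sealed tube
Reagents that add atoms: none
Why: Thermal intramolecular Diels–Alder reaction followed by retro-Diels–Alder loss of CO2, a known mode of 2-pyrones, 3-bromo-2-pyrones included, with tethered alkynes: pyrone C3 and C6 add across the alkyne to give bridged lactone 25, which expels CO2 irreversibly and leaves the benzene ring. Ring B closes as a six-membered carbocycle in the fused mode, because the four-carbon tether C4–C3–C2–C1 joins pyrone C6 to the internal alkyne carbon (new C4a–C8a bond); ring A is completed by the second bond C7–C8 and aromatised by the decarboxylation. No stereocentre is created, and the two bridgehead centres of 25 disappear with CO2, so both diastereomeric adducts converge on 26. The selectivity needed is regiochemical, and the tether length excludes the other orientation, so the pyrone methoxy group must end at C6, the bromine at C7 and the alkyne CH at C8. C1, C2 and C3 are spectators under neutral, base-free heating, and the ambiphilic bromopyrone together with the branched tether should compensate for the unactivated alkyne.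

Step 15
Reactants: 26 the bromo aryltetralin diacetate
Product: 28 [(1S,2R,3R)-1-Ar-7-hydroxy-6-methoxy-1,2,3,4-tetrahydronaphthalene-2,3-diyl]bis(methylene) diacetate, via pinacol boronate 27 (not isolated)
Conditions: B2pin2, PdCl2(dppf) (5 mol %), KOAc, 1,4-dioxane, 90 °C; then NaBO3·4H2O, THF/H2O, rt
Reagents that add atoms: sodium perborate, [Na+].[O-]OB=O; bis(pinacolato)diboron, CC1(C)OB(OC1(C)C)B1OC(C)(C)C(C)(C)O1 (to intermediate 27 only)
Why: Miyaura borylation (zerovalent palladium inserts into the C7–Br bond, acetate-assisted transmetalation with the diboron) followed by perborate oxidation with aryl migration from boron to oxygen; the mild oxidant should leave both acetates in place.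

Step 16
Reactants: 28 the C7 phenol benzyl ether
Product: 29 [(1S,2R,3R)-7-hydroxy-1-(4-hydroxy-3,5-dimethoxyphenyl)-6-methoxy-1,2,3,4-tetrahydronaphthalene-2,3-diyl]bis(methylene) diacetate (CNP0265800.1)
Conditions: H2 (1 atm), 10% Pd/C, EtOAc, rt
Reagents that add atoms: none
Why: Hydrogenolysis of the benzyl aryl ether over palladium; no halogen or alkene remains and the acetates are inert.

Compound list
1 | syringaldehyde | COc1cc(C=O)cc(OC)c1O | starting material
2 | 4-(benzyloxy)-3,5-dimethoxybenzaldehyde | O=Cc1cc(OC)c(OCc2ccccc2)c(OC)c1 | intermediate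
3 | Meldrum's acid | CC1(C)OC(=O)CC(=O)O1 | starting material
4 | 5-[4-(benzyloxy)-3,5-dimethoxybenzylidene]-2,2-dimethyl-1,3-dioxane-4,6-dione | CC1(C)OC(=O)C(=Cc2cc(OC)c(OCc3ccccc3)c(OC)c2)C(=O)O1 | intermediate
5 | ethynyltrimethylsilane | C#C[Si](C)(C)C | starting material
6 | 5-[(1S)-1-Ar-3-(trimethylsilyl)prop-2-yn-1-yl]-2,2-dimethyl-1,3-dioxane-4,6-dione | CC1(C)OC(=O)C(C(=O)O1)[C@H](C#C[Si](C)(C)C)c1cc(OC)c(OCc2ccccc2)c(OC)c1 | intermediate
7 | 2-[(1S)-1-Ar-3-(trimethylsilyl)prop-2-yn-1-yl]propanedioic acid (not isolated) | OC(=O)C(C(O)=O)[C@H](C#C[Si](C)(C)C)c1cc(OC)c(OCc2ccccc2)c(OC)c1 | intermediate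
8 | (3S)-3-Ar-5-(trimethylsilyl)pent-4-ynoic acid | OC(=O)C[C@H](C#C[Si](C)(C)C)c1cc(OC)c(OCc2ccccc2)c(OC)c1 | intermediate
9 | (4S)-4-benzyl-1,3-oxazolidin-2-one | O=C1N[C@@H](Cc2ccccc2)CO1 | starting material
10 | mixed pivalic anhydride of 8 (not isolated) | CC(C)(C)C(=O)OC(=O)C[C@H](C#C[Si](C)(C)C)c1cc(OC)c(OCc2ccccc2)c(OC)c1 | intermediate
11 | (4S)-4-benzyl-3-[(3S)-3-Ar-5-(trimethylsilyl)pent-4-ynoyl]-1,3-oxazolidin-2-one | O=C(C[C@H](C#C[Si](C)(C)C)c1cc(OC)c(OCc2ccccc2)c(OC)c1)N1[C@@H](Cc2ccccc2)COC1=O | intermediate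
12 | tert-butyl bromoacetate | CC(C)(C)OC(=O)CBr | starting material
13 | Z sodium enolate of 11 (not isolated) | [Na+].[O-]/C(=C\[C@H](C#C[Si](C)(C)C)c1cc(OC)c(OCc2ccccc2)c(OC)c1)N1[C@@H](Cc2ccccc2)COC1=O | intermediate
14 | tert-butyl (3S,4S)-4-Ar-3-{[(4S)-4-benzyl-2-oxo-1,3-oxazolidin-3-yl]carbonyl}-6-(trimethylsilyl)hex-5-ynoate | CC(C)(C)OC(=O)C[C@H](C(=O)N1[C@@H](Cc2ccccc2)COC1=O)[C@H](C#C[Si](C)(C)C)c1cc(OC)c(OCc2ccccc2)c(OC)c1 | intermediate
15 | tert-butyl (3S,4S)-4-Ar-3-(hydroxymethyl)-6-(trimethylsilyl)hex-5-ynoate (not isolated) | CC(C)(C)OC(=O)C[C@H](CO)[C@H](C#C[Si](C)(C)C)c1cc(OC)c(OCc2ccccc2)c(OC)c1 | intermediate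
16 | (4S)-4-[(1S)-1-Ar-3-(trimethylsilyl)prop-2-yn-1-yl]oxolan-2-one | O=C1C[C@H](CO1)[C@H](C#C[Si](C)(C)C)c1cc(OC)c(OCc2ccccc2)c(OC)c1 | intermediate
17 | 4-methoxy-6-methyl-2H-pyran-2-one | COC1=CC(=O)OC(C)=C1 | starting material
18 | 3-bromo-4-methoxy-6-methyl-2H-pyran-2-one | COC1=C(Br)C(=O)OC(C)=C1 | intermediate
19 | 3-bromo-6-(bromomethyl)-4-methoxy-2H-pyran-2-one | COC1=C(Br)C(=O)OC(CBr)=C1 | intermediate
20 | lithium enolate of 16 (not isolated) | [Li+].[O-]C1=C[C@H](CO1)[C@H](C#C[Si](C)(C)C)c1cc(OC)c(OCc2ccccc2)c(OC)c1 | intermediate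
21 | (3R,4R)-3-(PyrCH2)-4-[(1S)-1-Ar-3-(trimethylsilyl)prop-2-yn-1-yl]oxolan-2-one | COC1=C(Br)C(=O)OC(C[C@H]2C(=O)OC[C@@H]2[C@H](C#C[Si](C)(C)C)c2cc(OC)c(OCc3ccccc3)c(OC)c2)=C1 | intermediate
22 | (2R,3R)-2-[(1S)-1-Ar-3-(trimethylsilyl)prop-2-yn-1-yl]-3-(PyrCH2)butane-1,4-diol | COC1=C(Br)C(=O)OC(C[C@@H](CO)[C@H](CO)[C@H](C#C[Si](C)(C)C)c2cc(OC)c(OCc3ccccc3)c(OC)c2)=C1 | intermediate
23 | (2R,3R)-2-[(1S)-1-Ar-3-(trimethylsilyl)prop-2-yn-1-yl]-3-(PyrCH2)butane-1,4-diyl diacetate | COC1=C(Br)C(=O)OC(C[C@@H](COC(C)=O)[C@H](COC(C)=O)[C@H](C#C[Si](C)(C)C)c2cc(OC)c(OCc3ccccc3)c(OC)c2)=C1 | intermediate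
24 | (2R,3R)-2-[(1R)-1-Ar-prop-2-yn-1-yl]-3-(PyrCH2)butane-1,4-diyl diacetate (cycloaddition precursor) | COC1=C(Br)C(=O)OC(C[C@@H](COC(C)=O)[C@H](COC(C)=O)[C@H](C#C)c2cc(OC)c(OCc3ccccc3)c(OC)c2)=C1 | intermediate
25 | bridged bicyclic lactone cycloadduct (not isolated; bridgehead configuration left open, both adducts converge) | COC1=CC23C[C@@H](COC(C)=O)[C@H](COC(C)=O)[C@@H](c4cc(OC)c(OCc5ccccc5)c(OC)c4)C2=CC1(Br)C(=O)O3 | intermediate
26 | [(1S,2R,3R)-1-Ar-7-bromo-6-methoxy-1,2,3,4-tetrahydronaphthalene-2,3-diyl]bis(methylene) diacetate | COc1cc2c(cc1Br)[C@H](c1cc(OC)c(OCc3ccccc3)c(OC)c1)[C@@H](COC(C)=O)[C@H](COC(C)=O)C2 | intermediate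
27 | C7 pinacol boronate of 26 (not isolated) | COc1cc2c(cc1B1OC(C)(C)C(C)(C)O1)[C@H](c1cc(OC)c(OCc3ccccc3)c(OC)c1)[C@@H](COC(C)=O)[C@H](COC(C)=O)C2 | intermediate
28 | [(1S,2R,3R)-1-Ar-7-hydroxy-6-methoxy-1,2,3,4-tetrahydronaphthalene-2,3-diyl]bis(methylene) diacetate | COc1cc2c(cc1O)[C@H](c1cc(OC)c(OCc3ccccc3)c(OC)c1)[C@@H](COC(C)=O)[C@H](COC(C)=O)C2 | intermediate
29 | [(1S,2R,3R)-7-hydroxy-1-(4-hydroxy-3,5-dimethoxyphenyl)-6-methoxy-1,2,3,4-tetrahydronaphthalene-2,3-diyl]bis(methylene) diacetate (CNP0265800.1) | COc1cc2c(cc1O)[C@H](c1cc(OC)c(O)c(OC)c1)[C@@H](COC(C)=O)[C@H](COC(C)=O)C2 | target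

Total step count: 16.
Longest linear sequence: 14 steps (steps 1–7 and 10–16, from syringaldehyde); steps 8 and 9 are the two-step side branch to bromide 19.

Steps most likely to fail

1. Step 14. The unactivated alkyne may add more slowly than the bromopyrone degrades, or the propargylic C1–H may isomerise, at the temperature needed. The fallback sets out from 24 and comes back at 26, and turns the alkyne into a stronger, traceless dienophile. Radical addition of thiophenol (PhSH, AIBN, PhMe, 80 °C) should give the vinyl sulfide F1, and oxidation (mCPBA, CH2Cl2, 0 °C) the vinyl sulfone F2. Heating F2 (PhMe, 110–140 °C, i-Pr2NEt) should give the bridged sulfonyl lactone F3, which loses CO2 to the sulfonyl cyclohexadiene F4; elimination of benzenesulfinic acid then gives 26 with the same tether-enforced regiochemistry.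

2. Step 11. Chemoselectivity may be lost: hydride may add to the pyrone (at its carbonyl or at C6) before the hindered lactone is fully reduced. The fallback sets out from 21 and comes back at 26, and postpones the reduction until the pyrone has been consumed. Silver-catalysed desilylation of 21 (conditions of step 13) should give the alkynyl lactone F5. Thermolysis (conditions of step 14) should lead through the bridged adduct F6 to the trans-fused bromo aryltetralin lactone F7. LiBH4 (THF, rt) then reduces the lactone, now the only reducible group, to the diol F8, and Ac2O/pyridine/DMAP gives 26.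

3. Step 10. Proton transfer from the acidic CH2Br group of 19 to the strongly basic lithium enolate, or addition to the pyrone ring, may compete with SN2 alkylation. The fallback sets out from 16 and comes back at 21, and uses a malonate-type alkylation under weak base. C-Acylation of the lactone enolate (LiN(SiMe3)2 2 equiv, Boc2O, THF, −78 °C) should give the α-tert-butoxycarbonyl lactone F9. Its soft enolate (K2CO3, DMF, rt) should be alkylated by 19 to the quaternary lactone F10. TFA (CH2Cl2) should give the acid F11, which decarboxylates on warming (PhMe, 90 °C) to 21, the more stable trans lactone (DBU, cat., to equilibrate if needed).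

Further compounds
F1 | step 14 | vinyl sulfide from 24 (E shown; either alkene isomer serves) | COC1=C(Br)C(=O)OC(C[C@@H](COC(C)=O)[C@H](COC(C)=O)[C@H](/C=C/Sc2ccccc2)c2cc(OC)c(OCc3ccccc3)c(OC)c2)=C1
F2 | step 14 | vinyl sulfone from F1 | COC1=C(Br)C(=O)OC(C[C@@H](COC(C)=O)[C@H](COC(C)=O)[C@H](/C=C/S(=O)(=O)c2ccccc2)c2cc(OC)c(OCc3ccccc3)c(OC)c2)=C1
F3 | step 14 | bridged sulfonyl lactone cycloadduct (new centres left open) | COC1=CC23C[C@@H](COC(C)=O)[C@H](COC(C)=O)[C@@H](c4cc(OC)c(OCc5ccccc5)c(OC)c4)C2C(S(=O)(=O)c2ccccc2)C1(Br)C(=O)O3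
F4 | step 14 | 8-(phenylsulfonyl) cyclohexadiene after loss of CO2 (C8 and C8a left open) | COC1=C(Br)C(S(=O)(=O)c2ccccc2)C2C(=C1)C[C@@H](COC(C)=O)[C@H](COC(C)=O)[C@H]2c1cc(OC)c(OCc3ccccc3)c(OC)c1
F5 | step 11 | (3R,4R)-3-(PyrCH2)-4-[(1R)-1-Ar-prop-2-yn-1-yl]oxolan-2-one | COC1=C(Br)C(=O)OC(C[C@H]2C(=O)OC[C@@H]2[C@H](C#C)c2cc(OC)c(OCc3ccccc3)c(OC)c2)=C1
F6 | step 11 | bridged bicyclic lactone cycloadduct of F5 (bridgeheads left open) | COC1=CC23C[C@H]4C(=O)OC[C@@H]4[C@@H](c4cc(OC)c(OCc5ccccc5)c(OC)c4)C2=CC1(Br)C(=O)O3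
F7 | step 11 | trans-fused 7-bromo-6-methoxy-1-Ar aryltetralin 2,3-lactone (carbonyl on the C3 arm) | COc1cc2c(cc1Br)[C@H](c1cc(OC)c(OCc4ccccc4)c(OC)c1)[C@H]3COC(=O)[C@@H]3C2
F8 | step 11 | [(1S,2R,3R)-1-Ar-7-bromo-6-methoxy-1,2,3,4-tetrahydronaphthalene-2,3-diyl]dimethanol | COc1cc2c(cc1Br)[C@H](c1cc(OC)c(OCc3ccccc3)c(OC)c1)[C@@H](CO)[C@H](CO)C2
F9 | step 10 | tert-butyl 2-oxo-4-[(1S)-1-Ar-3-(trimethylsilyl)prop-2-yn-1-yl]oxolane-3-carboxylate (C3 epimers) | CC(C)(C)OC(=O)C1C(=O)OC[C@@H]1[C@H](C#C[Si](C)(C)C)c1cc(OC)c(OCc2ccccc2)c(OC)c1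
F10 | step 10 | tert-butyl 3-(PyrCH2)-2-oxo-4-[(1S)-1-Ar-3-(trimethylsilyl)prop-2-yn-1-yl]oxolane-3-carboxylate | COC1=C(Br)C(=O)OC(CC2(C(=O)OC(C)(C)C)C(=O)OC[C@@H]2[C@H](C#C[Si](C)(C)C)c2cc(OC)c(OCc3ccccc3)c(OC)c2)=C1
F11 | step 10 | 3-(PyrCH2)-2-oxo-4-[(1S)-1-Ar-3-(trimethylsilyl)prop-2-yn-1-yl]oxolane-3-carboxylic acid | COC1=C(Br)C(=O)OC(CC2(C(O)=O)C(=O)OC[C@@H]2[C@H](C#C[Si](C)(C)C)c2cc(OC)c(OCc3ccccc3)c(OC)c2)=C1
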